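**Retrosynthetic overview**

1. Target ⇐ fully acetal-protected chalcone, in one flask: asymmetric nucleophilic epoxidation (oxirane, source of both stereocentres), then acid frees one phenol, which opens the oxirane 6-endo to close pyranone ring C, and strips the MOM groups.
2. Chalcone ⇐ Claisen–Schmidt condensation of a prenylated, doubly protected acetophenone with MOM-isovanillin.
3. Acetophenone ⇐ 2',6'-dihydroxy-4'-methoxyacetophenone by nuclear C-prenylation, then a labile 1-ethoxyethyl (EE) acetal on the oxygen that becomes O1 and a MOM ether on the prenyl-flanked oxygen that becomes 5-OH; this fixes 6- over 8-prenyl.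
4. Ring order: rings A and B are bought as arenes; the oxirane and then ring C are both formed in the last operation.

Assumption: 2',6'-dihydroxy-4'-methoxyacetophenone is bought as a catalogue compound; the acetal carbon of the EE group is an unresolved stereocentre (about 1:1), written without configuration and lost in the last step.

**Route**

Step 1
Reactants: 1 1-(2,6-dihydroxy-4-methoxyphenyl)ethan-1-one; 2 prenyl bromide (1-bromo-3-methylbut-2-ene)
Product: 3 1-[2,6-dihydroxy-4-methoxy-3-(3-methylbut-2-en-1-yl)phenyl]ethan-1-one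
Conditions: 2 (0.9 equiv), 10% aq. KOH, 0 °C → rt
Reagents that add atoms: prenyl bromide (2), CC(C)=CCBr
Why: Nuclear prenylation (phenoxide C-alkylation) in water, where the solvated phenoxide oxygens steer the allylic bromide to carbon; the two open ring positions of 1 are equivalent, so only one mono-C-prenyl product is possible, and under-charging the bromide limits bis- and O-alkylation.

Step 2
Reactants: 3 1-[2,6-dihydroxy-4-methoxy-3-(3-methylbut-2-en-1-yl)phenyl]ethan-1-one; 4 ethyl vinyl ether
Product: 5 1-[6-(1-ethoxyethoxy)-2-hydroxy-4-methoxy-3-(3-methylbut-2-en-1-yl)phenyl]ethan-1-one (EE on the OH next to the ring H; the OH next to the prenyl group stays free)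
Conditions: 4 (1.2 equiv), PPTS (cat.), CH2Cl2, 0 °C → rt
Reagents that add atoms: ethyl vinyl ether (4), C=COCC
Why: Acid-catalysed acetalisation of a phenol with a vinyl ether, expected to take place at the less hindered OH (not flanked by the prenyl group) and to stop there because the remaining OH is locked in the hydrogen bond to the ketone, so the oxygen that will become O1 carries the most acid-labile group.

Step 3
Reactants: 5 1-[6-(1-ethoxyethoxy)-2-hydroxy-4-methoxy-3-(3-methylbut-2-en-1-yl)phenyl]ethan-1-one; 6 chloromethyl methyl ether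
Product: 7 1-[6-(1-ethoxyethoxy)-4-methoxy-2-(methoxymethoxy)-3-(3-methylbut-2-en-1-yl)phenyl]ethan-1-one
Conditions: NaH, DMF, 0 °C; then 6, 0 °C → rt
Reagents that add atoms: chloromethyl methyl ether (6), COCCl
Why: Williamson-type O-alkylation of the sodium phenoxide of the chelated, prenyl-flanked OH; the MOM ether is about a hundred times slower to cleave in acid than EE, which is the basis of the timing in step 6.

Step 4
Reactants: 8 isovanillin (3-hydroxy-4-methoxybenzaldehyde); 6 chloromethyl methyl ether
Product: 9 4-methoxy-3-(methoxymethoxy)benzaldehyde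
Conditions: 6, K2CO3, DMF, 0 °C → rt
Reagents that add atoms: chloromethyl methyl ether (6), COCCl
Why: Phenoxide O-alkylation (MOM protection) of an unhindered phenol, which removes the acidic OH that would slow the aldol step and disturb the basic epoxidation.

Step 5
Reactants: 7 1-[6-(1-ethoxyethoxy)-4-methoxy-2-(methoxymethoxy)-3-(3-methylbut-2-en-1-yl)phenyl]ethan-1-one; 9 4-methoxy-3-(methoxymethoxy)benzaldehyde
Product: 10 (2E)-1-[6-(1-ethoxyethoxy)-4-methoxy-2-(methoxymethoxy)-3-(3-methylbut-2-en-1-yl)phenyl]-3-[4-methoxy-3-(methoxymethoxy)phenyl]prop-2-en-1-one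
Conditions: KOH, EtOH/H2O, rt, 24–48 h
Reagents that add atoms: none
Why: Claisen–Schmidt condensation (crossed aldol, then E1cB dehydration) giving the E-enone; both acetals are base-stable, and with no free 2'-OH the chalcone cannot close to a flavanone.

Step 6
Reactants: 10 (2E)-1-[6-(1-ethoxyethoxy)-4-methoxy-2-(methoxymethoxy)-3-(3-methylbut-2-en-1-yl)phenyl]-3-[4-methoxy-3-(methoxymethoxy)phenyl]prop-2-en-1-one; 11 urea–hydrogen peroxide
Product: 15 (2R,3R)-3,5-dihydroxy-2-(3-hydroxy-4-methoxyphenyl)-7-methoxy-6-(3-methylbut-2-en-1-yl)-2,3-dihydro-4H-chromen-4-one, via epoxy ketone 12 (not isolated), via phenol epoxide 13 (not isolated), via bis-MOM dihydroflavonol 14 (not isolated)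
Conditions: (i) poly-L-leucine (cat.), 11 (1.3 equiv), DBU, THF, rt; (ii) Me2S (peroxide quench), then HCl/MeOH, 0 °C; (iii) 40 °C; one pot
Reagents that add atoms: urea–hydrogen peroxide (11), OO.NC(N)=O
Why: Proposed new method: a telescoped Juliá–Colonna epoxidation and acid-triggered cyclisation, in which the poly-L-leucine helix delivers hydroperoxide by Weitz–Scheffer conjugate addition (which leaves the electron-rich prenyl alkene alone) to one enone face to give the trans-(αR,βS)-oxirane 12, cold methanolic HCl then removes only the EE acetal, the single free phenol of 13 opens the protonated oxirane 6-endo at the p-methoxybenzylic carbon with inversion (Cβ S → C2 R) while the Cα–O bond is never broken (Cα R → C3 R) to give trans-14, and warming cleaves both MOM ethers; the closest known chemistry is the poly-amino-acid epoxidation of 2'-O-alkoxymethyl chalcones and their acid-mediated deprotective cyclisation to trans-dihydroflavonols.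

**Compound list**

1 | 1-(2,6-dihydroxy-4-methoxyphenyl)ethan-1-one | CC(=O)c1c(O)cc(OC)cc1O | starting material
2 | prenyl bromide (1-bromo-3-methylbut-2-ene) | CC(C)=CCBr | starting material
3 | 1-[2,6-dihydroxy-4-methoxy-3-(3-methylbut-2-en-1-yl)phenyl]ethan-1-one | CC(=O)c1c(O)cc(OC)c(CC=C(C)C)c1O | intermediate
4 | ethyl vinyl ether | C=COCC | starting material
5 | 1-[6-(1-ethoxyethoxy)-2-hydroxy-4-methoxy-3-(3-methylbut-2-en-1-yl)phenyl]ethan-1-one | CC(=O)c1c(OC(C)OCC)cc(OC)c(CC=C(C)C)c1O | intermediate
6 | chloromethyl methyl ether | COCCl | starting material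
7 | 1-[6-(1-ethoxyethoxy)-4-methoxy-2-(methoxymethoxy)-3-(3-methylbut-2-en-1-yl)phenyl]ethan-1-one | CC(=O)c1c(OC(C)OCC)cc(OC)c(CC=C(C)C)c1OCOC | intermediate
8 | isovanillin (3-hydroxy-4-methoxybenzaldehyde) | COc1ccc(C=O)cc1O | starting material
9 | 4-methoxy-3-(methoxymethoxy)benzaldehyde | COCOc1cc(C=O)ccc1OC | intermediate
10 | (2E)-1-[6-(1-ethoxyethoxy)-4-methoxy-2-(methoxymethoxy)-3-(3-methylbut-2-en-1-yl)phenyl]-3-[4-methoxy-3-(methoxymethoxy)phenyl]prop-2-en-1-one | CCOC(C)Oc1cc(OC)c(CC=C(C)C)c(OCOC)c1C(=O)/C=C/c1ccc(OC)c(OCOC)c1 | intermediate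
11 | urea–hydrogen peroxide | OO.NC(N)=O | starting material
12 | [6-(1-ethoxyethoxy)-4-methoxy-2-(methoxymethoxy)-3-(3-methylbut-2-en-1-yl)phenyl]{(2R,3S)-3-[4-methoxy-3-(methoxymethoxy)phenyl]oxiran-2-yl}methanone | CCOC(C)Oc1cc(OC)c(CC=C(C)C)c(OCOC)c1C(=O)[C@@H]2O[C@H]2c3ccc(OC)c(OCOC)c3 | intermediate
13 | [6-hydroxy-4-methoxy-2-(methoxymethoxy)-3-(3-methylbut-2-en-1-yl)phenyl]{(2R,3S)-3-[4-methoxy-3-(methoxymethoxy)phenyl]oxiran-2-yl}methanone | Oc1cc(OC)c(CC=C(C)C)c(OCOC)c1C(=O)[C@@H]2O[C@H]2c3ccc(OC)c(OCOC)c3 | intermediate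
14 | (2R,3R)-3-hydroxy-7-methoxy-5-(methoxymethoxy)-2-[4-methoxy-3-(methoxymethoxy)phenyl]-6-(3-methylbut-2-en-1-yl)-2,3-dihydro-4H-chromen-4-one | COc1ccc([C@H]2Oc3cc(OC)c(CC=C(C)C)c(OCOC)c3C(=O)[C@@H]2O)cc1OCOC | intermediate
15 | (2R,3R)-3,5-dihydroxy-2-(3-hydroxy-4-methoxyphenyl)-7-methoxy-6-(3-methylbut-2-en-1-yl)-2,3-dihydro-4H-chromen-4-one | COc1ccc([C@H]2Oc3cc(OC)c(CC=C(C)C)c(O)c3C(=O)[C@@H]2O)cc1O | target

**Totals and risks**

Total step count: 6. Longest linear sequence: 5 (steps 1, 2, 3, 5, 6); step 4 is a one-step side branch.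

Step 6 is the most likely to fail. The di-ortho-substituted, electron-rich enone may be epoxidised slowly or with only moderate ee. In the acid stage, methanol can capture the benzylic cation, a little cis (2S,3R) isomer can form, and a MOM group lost too early would let the 8-prenyl isomer in. The prenyl group may also hydrate or close onto the 5-OH at 40 °C. The final ee would be raised by crystallising 15. Fallback, setting out from 7: the methyl ketone is chlorinated (LiHMDS, THF, −78 °C, then NCS) to 2-chloro-1-[6-(1-ethoxyethoxy)-4-methoxy-2-(methoxymethoxy)-3-(3-methylbut-2-en-1-yl)phenyl]ethan-1-one F5. F5 is joined to aldehyde 9 in a catalytic asymmetric Darzens condensation (cinchona-derived quaternary ammonium phase-transfer catalyst, LiOH, CH2Cl2, 0 °C; the pseudo-enantiomer that gives the (2R,3S) oxirane is picked on a test scale). This makes the C–C bond and the trans-oxirane together without needing the enone to accept a peroxide. It comes back to the route at 12, now isolated and purified, which is put through the staged acid treatment of step 6 to 15.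

Step 1 is the second risk: C- against O-alkylation and over-prenylation usually hold this reaction to a 30–45% yield. Fallback, setting out from 1: mono-O-prenylation (2, K2CO3, acetone, reflux; the second OH stays chelated) gives 1-{2-hydroxy-4-methoxy-6-[(3-methylbut-2-en-1-yl)oxy]phenyl}ethan-1-one F1. A para-Claisen (Claisen then Cope) rearrangement of F1 in N,N-diethylaniline at 200 °C carries the prenyl group to the ring carbon para to the ether oxygen, next to the other OH. The ortho reverse-prenyl isomer is the by-product to remove. The fallback comes back to the route at 3.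

Step 2 is the third risk: the mono-acetalisation may not distinguish the two phenols cleanly. Fallback, setting out from 1, which fixes the difference by the order of events instead of by sterics: mono-MOM protection (6, K2CO3, acetone) gives 1-[2-hydroxy-4-methoxy-6-(methoxymethoxy)phenyl]ethan-1-one F2. O-Prenylation of its remaining OH (2, K2CO3, DMF, 60 °C) gives 1-{4-methoxy-2-(methoxymethoxy)-6-[(3-methylbut-2-en-1-yl)oxy]phenyl}ethan-1-one F3. The para-Claisen rearrangement of F3 (N,N-diethylaniline, 200 °C) places the prenyl group between the methoxy and MOM-oxy groups and frees the other oxygen, giving 1-[6-hydroxy-4-methoxy-2-(methoxymethoxy)-3-(3-methylbut-2-en-1-yl)phenyl]ethan-1-one F4. Its only OH is then capped with ethyl vinyl ether 4 (PPTS, CH2Cl2). The fallback comes back to the route at 7 and replaces steps 1–3.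

**Further compounds**

F1 | step 1 | 1-{2-hydroxy-4-methoxy-6-[(3-methylbut-2-en-1-yl)oxy]phenyl}ethan-1-one | CC(=O)c1c(O)cc(OC)cc1OCC=C(C)C
F2 | step 2 | 1-[2-hydroxy-4-methoxy-6-(methoxymethoxy)phenyl]ethan-1-one | CC(=O)c1c(O)cc(OC)cc1OCOC
F3 | step 2 | 1-{4-methoxy-2-(methoxymethoxy)-6-[(3-methylbut-2-en-1-yl)oxy]phenyl}ethan-1-one | CC(=O)c1c(OCC=C(C)C)cc(OC)cc1OCOC
F4 | step 2 | 1-[6-hydroxy-4-methoxy-2-(methoxymethoxy)-3-(3-methylbut-2-en-1-yl)phenyl]ethan-1-one | CC(=O)c1c(O)cc(OC)c(CC=C(C)C)c1OCOC
F5 | step 6 | 2-chloro-1-[6-(1-ethoxyethoxy)-4-methoxy-2-(methoxymethoxy)-3-(3-methylbut-2-en-1-yl)phenyl]ethan-1-one | O=C(CCl)c1c(OC(C)OCC)cc(OC)c(CC=C(C)C)c1OCOC
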